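**Retrosynthetic overview**

1. Feature: the target is a 14-membered carbocycle C1–C14 (13-membered through the furan oxygen; furan = C3–C6). It carries the fragile C8(OH)–C9H2–C10(=O)–C11(OH) ketol beside the C12=C13 enoate, and this array is treated as the hydrate of a C9≡C10 alkyne flanked by the C8 and C11 carbinols.
2. Endgame with the ring intact: ketol ⇐ (Z)-enol cyclic carbonate ⇐ gold-catalysed 5-exo-dig closure of the O11 tert-butyl carbonate onto C10 ⇐ macrocyclic propargylic alcohol.
3. Key disconnection C10–C11: CrCl2-mediated intramolecular addition of a C10 iodoalkyne to the C11 aldehyde of an (E)-2-formyl enoate closes the macrocycle and sets C11.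
4. Seco compound ⇐ Baylis–Hillman reaction at C13, 1,3-acetate transposition and oxidation (C11–C13). Furan ⇐ Feist–Benary condensation of a β-keto ester from (S)-carvone (C1–C4, C13, C14) with an α-chloroaldehyde from (S)-2-methylglycidol (C5–C10).
5. Ring order: furan ring first (step 12), 14-membered ring last (step 19). The C7–C10 arm comes in with the chloroaldehyde because a base would deprotonate a 2-alkylfuran-3-carboxylate at the lateral C2 methylene, not at C6.

Key step: step 19

Remark: cembrane numbering is used: C1 (CH bearing isopropenyl), C2, furan carbons C3–C6 (O between C3 and C6, CO2Me on C4), C7, C8 (C–CH3, O8), C9, C10, C11 (O11), C12 (CO2Me), C13, C14.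
Assumption: in step 19 the oxazoline–sulfonamide ligand is used as a single enantiomer; which enantiomer delivers C10 to the required face of the C11 aldehyde is settled in a trial run (both are made from valine).

**Route**

Step 1
Reactants: 1 (S)-carvone, (5S)-2-methyl-5-(prop-1-en-2-yl)cyclohex-2-en-1-one
Product: 2 (1S,4S,6S)-1-methyl-4-(prop-1-en-2-yl)-7-oxabicyclo[4.1.0]heptan-2-one (trans-carvone epoxide)
Conditions: H2O2 (30 % aq), NaOH (aq, cat.), MeOH, 0 °C
Reagents that add atoms: hydrogen peroxide, OO
Why: Weitz–Scheffer nucleophilic epoxidation: hydroperoxide adds conjugately to the enone on the face anti to the C5 isopropenyl group and closes the epoxide, while the electron-rich isopropenyl alkene does not react with the nucleophilic oxidant; the two new epoxide centres are removed again in step 2.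

Step 2
Reactants: 2 trans-carvone epoxide
Product: 3 (3S)-5-oxo-3-(prop-1-en-2-yl)pentanoic acid
Conditions: H2SO4 (aq, cat.), THF–H2O, 23 °C; then NaIO4, 0 → 23 °C
Reagents that add atoms: water, O
Why: Acid opens the epoxide to the keto diol and periodate (Malaprade cleavage) then cuts the C2–C3 glycol and the resulting 1,2-dicarbonyl unit, excising the methyl-bearing carbon as acetic acid and leaving a carboxylic acid and an aldehyde on the two arms of the untouched isopropenyl stereocentre.

Step 3
Reactants: 3 (3S)-5-oxo-3-(prop-1-en-2-yl)pentanoic acid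
Product: 4 methyl (3S)-5,5-dimethoxy-3-(prop-1-en-2-yl)pentanoate
Conditions: HC(OMe)3, MeOH, TsOH·H2O (cat.), 40 °C
Reagents that add atoms: trimethyl orthoformate, COC(OC)OC; methanol, CO
Why: Acid-catalysed acetalisation with the orthoformate as water scavenger and concurrent Fischer esterification mask the aldehyde (future C13) as a base-stable dimethyl acetal; the stereocentre is not involved.

Step 4
Reactants: 4 methyl (3S)-5,5-dimethoxy-3-(prop-1-en-2-yl)pentanoate
Product: 5 (3S)-5,5-dimethoxy-3-(prop-1-en-2-yl)pentanoic acid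
Conditions: LiOH, THF–H2O, 23 °C; cold dilute HCl to pH 4
Reagents that add atoms: lithium hydroxide, [Li+].[OH-]
Why: Saponification of the methyl ester with hydroxide frees the acid needed for chain extension, the acetal being stable to base and to the brief cold acidification.

Step 5
Reactants: 5 (3S)-5,5-dimethoxy-3-(prop-1-en-2-yl)pentanoic acid
Product: 7 methyl (5S)-7,7-dimethoxy-3-oxo-5-(prop-1-en-2-yl)heptanoate, via acyl imidazolide 6 (not isolated)
Conditions: CDI, THF, 23 °C; then Mg(O2CCH2CO2Me)2, THF, 40 °C; dilute HCl work-up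
Reagents that add atoms: magnesium bis(methyl malonate), COC(=O)CC(=O)[O-].COC(=O)CC(=O)[O-].[Mg+2]; N,N′-carbonyldiimidazole, O=C(n1ccnc1)n1ccnc1 (imidazolyl group of 6 only)
Why: Masamune–Brooks homologation: the acyl imidazolide C-acylates the magnesium enolate of the malonate half ester and the adduct decarboxylates to the methyl β-keto ester under neutral conditions that spare the acetal.

Step 6
Reactants: 8 (S)-2-methylglycidol, [(2S)-2-methyloxiran-2-yl]methanol
Product: 9 (2R)-2-methylhex-5-ene-1,2-diol
Conditions: allylmagnesium chloride (3 equiv), CuI (10 mol %), THF, −40 → 0 °C; NH4Cl work-up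
Reagents that add atoms: allylmagnesium chloride, C=CC[Mg]Cl
Why: Copper-catalysed SN2 opening of the epoxide at its unsubstituted CH2 by the allyl Grignard reagent (the first equivalent deprotonates the hydroxyl); the quaternary carbon, future C8, is not touched and keeps its configuration, its CIP label changing from S to R only because the substituent ranking changes.

Step 7
Reactants: 9 (2R)-2-methylhex-5-ene-1,2-diol
Product: 10 (2R)-2-methyl-1,2-bis(triethylsilyloxy)hex-5-ene
Conditions: Et3SiOTf (2.4 equiv), 2,6-lutidine, CH2Cl2, −78 → 0 °C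
Reagents that add atoms: triethylsilyl triflate, CC[Si](CC)(CC)OS(=O)(=O)C(F)(F)F
Why: Silylation with the silyl triflate and a hindered pyridine base protects both hydroxyls, including the tertiary one that must stay masked until the last step.

Step 8
Reactants: 10 (2R)-2-methyl-1,2-bis(triethylsilyloxy)hex-5-ene
Product: 11 (2R)-2-methyl-2-(triethylsilyloxy)hex-5-enal
Conditions: (COCl)2, DMSO, CH2Cl2, −78 → −30 °C; then Et3N, −78 → 0 °C
Reagents that add atoms: none
Why: Swern oxidation of a primary triethylsilyl ether: the chlorodimethylsulfonium ion attacks the unhindered primary silyl ether oxygen, Et3SiCl leaves and the alkoxysulfonium ylide collapses to the aldehyde, while the hindered tertiary silyl ether is inert.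

Step 9
Reactants: 11 (2R)-2-methyl-2-(triethylsilyloxy)hex-5-enal
Product: 12 (3R)-3-methyl-3-(triethylsilyloxy)hept-6-en-1-yne
Conditions: dimethyl (1-diazo-2-oxopropyl)phosphonate, K2CO3, MeOH, 0 → 23 °C
Reagents that add atoms: dimethyl (1-diazo-2-oxopropyl)phosphonate, CC(=O)C(=[N+]=[N-])P(=O)(OC)OC
Why: Ohira–Bestmann (Seyferth–Gilbert) homologation: the diazomethylphosphonate anion formed in situ adds to the aldehyde and cycloelimination, loss of N2 and 1,2-hydrogen shift give the terminal alkyne that becomes C9≡C10; the adjacent centre is quaternary and cannot epimerise.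

Step 10
Reactants: 12 (3R)-3-methyl-3-(triethylsilyloxy)hept-6-en-1-yne
Product: 13 (4R)-4-methyl-4-(triethylsilyloxy)hex-5-ynal
Conditions: O3, CH2Cl2–MeOH, −78 °C (stopped at the end point); then PPh3, → 23 °C
Reagents that add atoms: ozone, [O-][O+]=O
Why: Ozonolysis with reductive work-up cleaves the monosubstituted alkene, which reacts far faster with ozone than the terminal alkyne, to the aldehyde whose carbonyl carbon becomes furan C5.

Step 11
Reactants: 13 (4R)-4-methyl-4-(triethylsilyloxy)hex-5-ynal
Product: 14 (4R)-2-chloro-4-methyl-4-(triethylsilyloxy)hex-5-ynal (both C2 epimers)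
Conditions: NCS, L-prolinamide (10 mol %), CH2Cl2, 0 → 23 °C
Reagents that add atoms: N-chlorosuccinimide, O=C1CCC(=O)N1Cl
Why: Enamine-catalysed α-chlorination: the prolinamide enamine of the aldehyde attacks NCS at the only α-carbon; the new C–Cl centre is formed as a mixture, which is irrelevant because this carbon becomes the sp2 furan carbon C6.

Step 12
Reactants: 7 methyl (5S)-7,7-dimethoxy-3-oxo-5-(prop-1-en-2-yl)heptanoate; 14 (4R)-2-chloro-4-methyl-4-(triethylsilyloxy)hex-5-ynal
Product: 16 methyl 2-[(2R)-4,4-dimethoxy-2-(prop-1-en-2-yl)butyl]-5-[(2R)-2-methyl-2-(triethylsilyloxy)but-3-yn-1-yl]furan-3-carboxylate, via hydroxydihydrofuran 15 (not isolated)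
Conditions: pyridine, 50 °C; then PPTS (cat.), 4 Å MS, toluene, 50 °C
Reagents that add atoms: none
Why: Feist–Benary furan synthesis: the doubly activated C4 methylene of 7 adds to the aldehyde of 14, the ketone enol oxygen displaces the secondary chloride (5-exo-tet) to give 15 and acid-catalysed dehydration aromatises, so that the aldehyde carbon becomes C5, the chlorinated carbon becomes C6 with its C7–C10 arm in place and no metalation of the furoate is needed.

Step 13
Reactants: 16 furan acetal
Product: 17 methyl 5-[(2R)-2-methyl-2-(triethylsilyloxy)but-3-yn-1-yl]-2-[(2R)-4-oxo-2-(prop-1-en-2-yl)butyl]furan-3-carboxylate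
Conditions: PPTS (0.2 equiv), acetone–H2O (9:1), 23 °C
Reagents that add atoms: water, O
Why: Pyridinium-catalysed hydrolysis (transacetalisation to acetone) of the acyclic dimethyl acetal, which is far more labile than the hindered tertiary silyl ether, frees the C13 aldehyde.

Step 14
Reactants: 17 furan aldehyde; 18 methyl acrylate
Product: 19 methyl 2-[(2S)-4-hydroxy-5-(methoxycarbonyl)-2-(prop-1-en-2-yl)hex-5-en-1-yl]-5-[(2R)-2-methyl-2-(triethylsilyloxy)but-3-yn-1-yl]furan-3-carboxylate (both C13 epimers)
Conditions: methyl acrylate (5 equiv), DABCO (1 equiv), MeOH (3 equiv), 23 °C, 3–5 d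
Reagents that add atoms: none
Why: Morita–Baylis–Hillman reaction: the DABCO–acrylate zwitterion adds to the unhindered aldehyde and elimination of DABCO gives the α-methylene β-hydroxy ester (C11–C13); the C13 carbinol forms as both epimers, which is harmless because C13 becomes sp2 in step 15.

Step 15
Reactants: 19 Baylis–Hillman adduct
Product: 21 methyl 2-[(2S,4E)-6-acetoxy-5-(methoxycarbonyl)-2-(prop-1-en-2-yl)hex-4-en-1-yl]-5-[(2R)-2-methyl-2-(triethylsilyloxy)but-3-yn-1-yl]furan-3-carboxylate, via Baylis–Hillman acetate 20 (not isolated)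
Conditions: Ac2O, Et3N, DMAP (cat.), CH2Cl2, 0 °C; then DABCO (0.5 equiv), THF, 65 °C
Reagents that add atoms: acetic anhydride, CC(=O)OC(C)=O
Why: Acetylation followed by DABCO-catalysed 1,3-transposition of the Baylis–Hillman acetate (SN2′ addition of DABCO, return of acetate to the CH2 terminus) under thermodynamic control gives the primary allylic acetate with the trisubstituted (E)-enoate in which C14 is trans to the ester, the geometry of the target.

Step 16
Reactants: 21 rearranged allylic acetate
Product: 22 methyl 2-[(2S,4E)-6-hydroxy-5-(methoxycarbonyl)-2-(prop-1-en-2-yl)hex-4-en-1-yl]-5-[(2R)-2-methyl-2-(triethylsilyloxy)but-3-yn-1-yl]furan-3-carboxylate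
Conditions: K2CO3 (0.3 equiv), MeOH, 0 °C
Reagents that add atoms: none
Why: Base-catalysed transesterification with methanol removes the primary acetate; the two methyl esters can only exchange methoxide for methoxide, and the silyl ether and alkyne are stable.

Step 17
Reactants: 22 allylic alcohol
Product: 23 methyl 2-[(2S,4E)-6-hydroxy-5-(methoxycarbonyl)-2-(prop-1-en-2-yl)hex-4-en-1-yl]-5-[(2R)-4-iodo-2-methyl-2-(triethylsilyloxy)but-3-yn-1-yl]furan-3-carboxylate
Conditions: NIS, AgNO3 (10 mol %), acetone, 23 °C, dark
Reagents that add atoms: N-iodosuccinimide, O=C1CCC(=O)N1I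
Why: Silver-catalysed iodination of the terminal alkyne: the silver acetylide is iodinated by NIS under neutral conditions that leave the alkenes, the furan and the allylic alcohol alone.

Step 18
Reactants: 23 iodoalkyne allylic alcohol
Product: 24 methyl 2-[(2S,4E)-5-formyl-5-(methoxycarbonyl)-2-(prop-1-en-2-yl)pent-4-en-1-yl]-5-[(2R)-4-iodo-2-methyl-2-(triethylsilyloxy)but-3-yn-1-yl]furan-3-carboxylate (seco iodoalkyne 2-formyl enoate)
Conditions: MnO2 (activated, excess), CH2Cl2, 23 °C
Reagents that add atoms: none
Why: MnO2 oxidises the allylic primary alcohol selectively and stops at the aldehyde; the 2-formyl enoate keeps C14 cis to the formyl group and trans to the ester, its less strained geometry.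

Step 19
Reactants: 24 seco iodoalkyne 2-formyl enoate
Product: 25 macrocyclic propargylic alcohol (1S,8R,11R,12E): the 14-membered furan-bridged ring of the target with C9≡C10 in place of C9H2–C10(=O), OSiEt3 on C8 and OH on C11
Conditions: CrCl2 (8 equiv), N-[2-(4-isopropyl-4,5-dihydro-1,3-oxazol-2-yl)-6-methylphenyl]methanesulfonamide (9 equiv, of the handedness required for the 11R alcohol), Et3N (9 equiv), THF, 23 °C; 24 added by syringe pump over 12 h to 2 mM
Reagents that add atoms: none
Why: Two equivalents of divalent chromium insert into the C10–I bond to give an alkynyl species of trivalent chromium, which adds 1,2 to the C11 formyl group; organochromium reagents are aldehyde-selective and ignore the two methyl esters and the Michael position C13. The closest known reaction is the Nozaki–Hiyama–Kishi coupling of 1-iodoalkynes with aldehydes, which is established for ring closure and, with oxazoline–sulfonamide ligands on chromium, for face-selective additions. The 14-membered carbocycle (13-membered through the furan oxygen) closes by this intramolecular C10–C11 bond formation under high dilution, helped by the rigid furan, the (E)-enoate and the linear alkyne, which leave few rotatable bonds. The new C11 carbinol is set by reagent control from the chiral sulfonamide ligand, because C1 and C8 are too remote to bias the aldehyde faces; the required alcohol is (11R) by CIP here and becomes (11S) in the ketol without any change at the centre. The step needs chemoselectivity for the C–I bond and the aldehyde and retention of the C12=C13 geometry: the alkynyl C–I bond is the only bond divalent chromium inserts into, and the enal already sits in its more stable geometry with C14 trans to the ester.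

Step 20
Reactants: 25 macrocyclic propargylic alcohol
Product: 26 O11 tert-butyl carbonate of 25 (1S,8R,11R,12E)
Conditions: Boc2O (1.5 equiv), DMAP (0.2 equiv), MeCN, 23 °C
Reagents that add atoms: di-tert-butyl dicarbonate, CC(C)(C)OC(=O)OC(=O)OC(C)(C)C
Why: DMAP-catalysed acylation of the secondary propargylic alcohol with Boc2O; O8 is silylated, so the participating carbonate is placed on O11 only and C11 is not touched.

Step 21
Reactants: 26 macrocyclic propargylic tert-butyl carbonate
Product: 27 macrocyclic (Z)-enol cyclic carbonate (1S,8R,9Z,11S,12E): 1,3-dioxolan-2-one spanning O10–C10 and O11–C11 with exocyclic C10=C9, OSiEt3 on C8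
Conditions: Ph3PAuNTf2 (5 mol %), CH2Cl2, 23 °C
Reagents that add atoms: none
Why: Gold-catalysed cyclisation of a propargylic tert-butyl carbonate: the monovalent gold cation activates C9≡C10, the carbonate carbonyl oxygen attacks C10 anti to gold (5-exo-dig; 6-endo attack at C9 is disfavoured by ring size and by the quaternary C8), the tert-butyl group leaves as 2-methylpropene and protodeauration gives the (Z)-alkylidene cyclic carbonate with C11 unchanged.

Step 22
Reactants: 27 macrocyclic enol cyclic carbonate
Product: 28 8-O-triethylsilyl ether of the target (1S,8R,11S,12E)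
Conditions: H2O (20 equiv), Et3N (0.3 equiv), MeCN, 0 → 23 °C
Reagents that add atoms: none
Why: Acyl cleavage of an activated enol carbonate: water adds to the carbonate carbonyl under mild amine catalysis, the C10 enolate leaves and is protonated at C9 to give the ketone and the O11 hydrogen carbonate loses CO2, so the ketol appears without strong base while O8 stays silylated and retro-aldol cleavage is blocked.

Step 23
Reactants: 28 8-O-triethylsilyl ether of the target
Product: 29 target CNP0225662.1 (1S,8R,11S,12E)
Conditions: HF·pyridine, pyridine, THF, 0 °C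
Reagents that add atoms: none
Why: Fluoride cleavage of the tertiary silyl ether under buffered weakly acidic conditions that the β-hydroxy ketone tolerates; no stereocentre is touched and the product is the target.

**Compound list**

1 | (S)-carvone | CC1=CC[C@H](C(C)=C)CC1=O | starting material
2 | (1S,4S,6S)-1-methyl-4-(prop-1-en-2-yl)-7-oxabicyclo[4.1.0]heptan-2-one | C[C@]12O[C@H]1C[C@H](C(C)=C)CC2=O | intermediate
3 | (3S)-5-oxo-3-(prop-1-en-2-yl)pentanoic acid | O=CC[C@H](C(C)=C)CC(=O)O | intermediate
4 | methyl (3S)-5,5-dimethoxy-3-(prop-1-en-2-yl)pentanoate | COC(OC)C[C@H](C(C)=C)CC(=O)OC | intermediate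
5 | (3S)-5,5-dimethoxy-3-(prop-1-en-2-yl)pentanoic acid | COC(OC)C[C@H](C(C)=C)CC(=O)O | intermediate
6 | 1-[(3S)-5,5-dimethoxy-3-(prop-1-en-2-yl)pentanoyl]imidazole (acyl imidazolide, not isolated) | COC(OC)C[C@H](C(C)=C)CC(=O)n1ccnc1 | intermediate
7 | methyl (5S)-7,7-dimethoxy-3-oxo-5-(prop-1-en-2-yl)heptanoate | COC(OC)C[C@H](C(C)=C)CC(=O)CC(=O)OC | intermediate
8 | (S)-2-methylglycidol | OC[C@@]1(C)CO1 | starting material
9 | (2R)-2-methylhex-5-ene-1,2-diol | OC[C@](C)(O)CCC=C | intermediate
10 | (2R)-2-methyl-1,2-bis(triethylsilyloxy)hex-5-ene | CC[Si](CC)(CC)OC[C@](C)(O[Si](CC)(CC)CC)CCC=C | intermediate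
11 | (2R)-2-methyl-2-(triethylsilyloxy)hex-5-enal | O=C[C@](C)(O[Si](CC)(CC)CC)CCC=C | intermediate
12 | (3R)-3-methyl-3-(triethylsilyloxy)hept-6-en-1-yne | C#C[C@](C)(O[Si](CC)(CC)CC)CCC=C | intermediate
13 | (4R)-4-methyl-4-(triethylsilyloxy)hex-5-ynal | C#C[C@](C)(O[Si](CC)(CC)CC)CCC=O | intermediate
14 | (4R)-2-chloro-4-methyl-4-(triethylsilyloxy)hex-5-ynal (C2 epimers) | C#C[C@](C)(O[Si](CC)(CC)CC)CC(Cl)C=O | intermediate
15 | methyl 2-[(2R)-4,4-dimethoxy-2-(prop-1-en-2-yl)butyl]-4-hydroxy-5-[(2R)-2-methyl-2-(triethylsilyloxy)but-3-yn-1-yl]-4,5-dihydrofuran-3-carboxylate (hydroxydihydrofuran, not isolated, ring epimers) | C#C[C@](C)(O[Si](CC)(CC)CC)CC1OC(C[C@@H](C(C)=C)CC(OC)OC)=C(C(=O)OC)C1O | intermediate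
16 | methyl 2-[(2R)-4,4-dimethoxy-2-(prop-1-en-2-yl)butyl]-5-[(2R)-2-methyl-2-(triethylsilyloxy)but-3-yn-1-yl]furan-3-carboxylate | C#C[C@](C)(O[Si](CC)(CC)CC)CC1=CC(C(=O)OC)=C(C[C@@H](C(C)=C)CC(OC)OC)O1 | intermediate
17 | methyl 5-[(2R)-2-methyl-2-(triethylsilyloxy)but-3-yn-1-yl]-2-[(2R)-4-oxo-2-(prop-1-en-2-yl)butyl]furan-3-carboxylate | C#C[C@](C)(O[Si](CC)(CC)CC)CC1=CC(C(=O)OC)=C(C[C@@H](C(C)=C)CC=O)O1 | intermediate
18 | methyl acrylate | C=CC(=O)OC | starting material
19 | methyl 2-[(2S)-4-hydroxy-5-(methoxycarbonyl)-2-(prop-1-en-2-yl)hex-5-en-1-yl]-5-[(2R)-2-methyl-2-(triethylsilyloxy)but-3-yn-1-yl]furan-3-carboxylate (C13 epimers) | C#C[C@](C)(O[Si](CC)(CC)CC)CC1=CC(C(=O)OC)=C(C[C@@H](C(C)=C)CC(O)C(=C)C(=O)OC)O1 | intermediate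
20 | methyl 2-[(2S)-4-acetoxy-5-(methoxycarbonyl)-2-(prop-1-en-2-yl)hex-5-en-1-yl]-5-[(2R)-2-methyl-2-(triethylsilyloxy)but-3-yn-1-yl]furan-3-carboxylate (Baylis–Hillman acetate, not isolated) | C#C[C@](C)(O[Si](CC)(CC)CC)CC1=CC(C(=O)OC)=C(C[C@@H](C(C)=C)CC(OC(C)=O)C(=C)C(=O)OC)O1 | intermediate
21 | methyl 2-[(2S,4E)-6-acetoxy-5-(methoxycarbonyl)-2-(prop-1-en-2-yl)hex-4-en-1-yl]-5-[(2R)-2-methyl-2-(triethylsilyloxy)but-3-yn-1-yl]furan-3-carboxylate | C#C[C@](C)(O[Si](CC)(CC)CC)CC1=CC(C(=O)OC)=C(C[C@@H](C(C)=C)C/C=C(/C(=O)OC)COC(C)=O)O1 | intermediate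
22 | methyl 2-[(2S,4E)-6-hydroxy-5-(methoxycarbonyl)-2-(prop-1-en-2-yl)hex-4-en-1-yl]-5-[(2R)-2-methyl-2-(triethylsilyloxy)but-3-yn-1-yl]furan-3-carboxylate | C#C[C@](C)(O[Si](CC)(CC)CC)CC1=CC(C(=O)OC)=C(C[C@@H](C(C)=C)C/C=C(/C(=O)OC)CO)O1 | intermediate
23 | methyl 2-[(2S,4E)-6-hydroxy-5-(methoxycarbonyl)-2-(prop-1-en-2-yl)hex-4-en-1-yl]-5-[(2R)-4-iodo-2-methyl-2-(triethylsilyloxy)but-3-yn-1-yl]furan-3-carboxylate | IC#C[C@](C)(O[Si](CC)(CC)CC)CC1=CC(C(=O)OC)=C(C[C@@H](C(C)=C)C/C=C(/C(=O)OC)CO)O1 | intermediate
24 | methyl 2-[(2S,4E)-5-formyl-5-(methoxycarbonyl)-2-(prop-1-en-2-yl)pent-4-en-1-yl]-5-[(2R)-4-iodo-2-methyl-2-(triethylsilyloxy)but-3-yn-1-yl]furan-3-carboxylate (key-step precursor) | IC#C[C@](C)(O[Si](CC)(CC)CC)CC1=CC(C(=O)OC)=C(C[C@@H](C(C)=C)C/C=C(/C(=O)OC)C=O)O1 | intermediate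
25 | macrocyclic propargylic alcohol (1S,8R,11R,12E), C9≡C10, 8-OSiEt3, 11-OH (key-step product) | C=C(C)[C@H]1C/C=C(/C(=O)OC)[C@H](O)C#C[C@](C)(O[Si](CC)(CC)CC)CC2=CC(C(=O)OC)=C(C1)O2 | intermediate
26 | O11 tert-butyl carbonate of 25 (1S,8R,11R,12E) | C=C(C)[C@H]1C/C=C(/C(=O)OC)[C@H](OC(=O)OC(C)(C)C)C#C[C@](C)(O[Si](CC)(CC)CC)CC2=CC(C(=O)OC)=C(C1)O2 | intermediate
27 | macrocyclic (Z)-enol cyclic carbonate (1S,8R,9Z,11S,12E) | C=C(C)[C@H]1C/C=C(/C(=O)OC)[C@@H]3OC(=O)O/C3=C\[C@](C)(O[Si](CC)(CC)CC)CC2=CC(C(=O)OC)=C(C1)O2 | intermediate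
28 | 8-O-triethylsilyl ether of the target (1S,8R,11S,12E) | C=C(C)[C@H]1C/C=C(/C(=O)OC)[C@H](O)C(=O)C[C@](C)(O[Si](CC)(CC)CC)CC2=CC(C(=O)OC)=C(C1)O2 | intermediate
29 | CNP0225662.1 (1S,8R,11S,12E) | C=C(C)[C@H]1C/C=C(/C(=O)OC)[C@H](O)C(=O)C[C@](C)(O)CC2=CC(C(=O)OC)=C(C1)O2 | target

**Step count and risks**

Total steps: 23. Longest linear sequence: 18 steps (8 → 29: steps 6–11, then 12–23); the carvone branch contributes 5 steps before the convergence in step 12.

Three steps most likely to fail:

1. Step 19 (macrocyclisation). What may go wrong: intermolecular coupling competes with ring closure at practical dilution, and ligand control over the two faces of the C11 aldehyde is weak or mismatched, so both C11 epimers form. Fallback, which moves the stereocontrol from C–C bond formation to a ketone reduction: it sets out from 25 obtained as a C11 epimer mixture. Dess–Martin periodinane (NaHCO3, CH2Cl2, 0 °C) oxidises both epimers to the macrocyclic ynone F1. Reduction with a B-methyl CBS oxazaborolidine and catecholborane at −78 °C, which reads the alkynyl arm as the small group (catalyst enantiomer chosen on that model), returns 25 as the single (11R) alcohol, and the route continues with step 20.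

2. Step 21 (gold cyclisation). What may go wrong: the cationic gold catalyst ionises or transposes the carbonate, which is both allylic and propargylic, or the carbonyl oxygen attacks C9 (6-endo). Fallback without Boc group and without gold: it sets out from alcohol 25 and comes back at 27. Carboxylative cyclisation of the propargylic alcohol with CO2 (AgOAc cat., DBU, CO2 1 atm, toluene, 23 °C), in which the O11 carbonate anion adds anti to the silver-activated alkyne at C10, gives the same (Z)-enol carbonate; this fallback makes no new compound (F0).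

3. Step 14 (Baylis–Hillman reaction). What may go wrong: the amine-catalysed coupling is slow and reversible on a β-branched aldehyde, and over the days needed aldol self-condensation of 17 and stalling erode conversion. Fallback with a stoichiometric organoaluminium nucleophile instead of amine catalysis: it sets out from 17 and comes back at 19. Hydroalumination of methyl propiolate with iBu2AlH/HMPA (THF, 0 °C) gives the α-aluminoacrylate, which adds to the aldehyde of 17 within hours to give the same adduct 19; this fallback makes no new compound (F0).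

Further compounds
F0 | step 14 | none | none
F1 | step 19 | macrocyclic ynone (1S,8R,12E), C11 ketone of 25 | C=C(C)[C@H]1C/C=C(/C(=O)OC)C(=O)C#C[C@](C)(O[Si](CC)(CC)CC)CC2=CC(C(=O)OC)=C(C1)O2
F0 | step 21 | none | none
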